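**Retrosynthetic overview**
1. Numbering: the ring atoms run from C1 (carries the exocyclic =CH2) to C14 (free carbinol) in the order of the SMILES string, and C18 is the oxymethyl carbon on C11. The only ring, the 14-membered carbocycle, is closed three steps before the target.
2. Feature used: C11 is the fully substituted carbon of the C10=C11 alkene, and its ring neighbour C12H2 lies cis to C9. C12–C13–C14(O)–C1 is the chain of a 4-hydroxy acid less its carboxyl carbon, so C11–C12 is cut to a (Z)-C11 iodide and a C12 radical released from a redox-active ester.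
3. The seco chain is cut at C8–C9. An (E)-allylboronate adds anti-selectively, under catalyst control, to (Z)-3-iodo-4-silyloxybut-2-enal (C9–C11 and C18, from but-2-yne-1,4-diol); this step also creates the isopropenyl group.
4. The boronate chain comes from (R)-5-oxotetrahydrofuran-2-carboxylic acid (C14 stereocentre, C1, C12, C13 and the carbon later expelled), a malonate CH2 (C2), geranyl bromide (C3–C8 and the isopropenyl and methyl carbons) and CH2Br2 (=CH2).
5. Endgame: both TES ethers are removed, C9–OH and C18–OH are acetylated, and the C14 TBS ether is removed.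

Key step: step 16

Remark: (R)-TRIP is assumed to open the Re face of the enal, as the accepted model for aldehyde allylboration predicts. The sense is to be checked by Mosher ester analysis of the allylboration product, and the antipodal acid is equally available.

**Route**

Step 1
Reactants: 1 (R)-5-oxotetrahydrofuran-2-carboxylic acid; 2 allyl hydrogen malonate
Product: 4 allyl 3-oxo-3-[(2R)-5-oxotetrahydrofuran-2-yl]propanoate, via acyl imidazolide 3 (not isolated)
Conditions: CDI, THF, rt; then 2, MgCl2, Et3N, MeCN/THF, rt; aq. citric acid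
Reagents that add atoms: 1,1'-carbonyldiimidazole, O=C(n1ccnc1)n1ccnc1 (its imidazolyl group stays only in 3)
Why: Masamune–Brooks homologation, in which the acyl imidazolide C-acylates the magnesium enolate of the malonate half-ester and loss of CO2 drives the reaction under near-neutral conditions, so the lactone and the C14 stereocentre taken from 1 should be untouched.

Step 2
Reactants: 4 allyl β-keto ester; 5 geranyl bromide
Product: 6 allyl (4E)-5,9-dimethyl-2-[(2R)-5-oxotetrahydrofuran-2-carbonyl]deca-4,8-dienoate (both C2 epimers)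
Conditions: K2CO3, acetone, rt
Reagents that add atoms: none
Why: SN2 C-alkylation of a stabilised β-keto ester enolate by a primary allylic bromide keeps the E alkene; only the position between the two carbonyls is deprotonated, so C14 is not enolised, and the new C2 centre is erased in step 3.

Step 3
Reactants: 6 geranylated allyl β-keto ester
Product: 7 (5R)-5-[(4E)-5,9-dimethyldeca-4,8-dienoyl]dihydrofuran-2(3H)-one
Conditions: Pd(OAc)2 (5 mol%), PPh3 (20 mol%), HCO2H, Et3N, THF, rt
Reagents that add atoms: none
Why: Tsuji deallylation–decarboxylation with formate, in which zerovalent palladium ionises only the allyl ester, CO2 is lost at room temperature and the enolate is protonated in a buffered medium that should not epimerise C14.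

Step 4
Reactants: 7 homogeranyl ketone
Product: 8 (5R)-5-[(5E)-6,10-dimethylundeca-1,5,9-trien-2-yl]dihydrofuran-2(3H)-one
Conditions: Zn, CH2Br2, TiCl4, THF (pre-aged, −40 to 5 °C); then 7, CH2Cl2, 0 °C to rt; aq. NaHCO3
Reagents that add atoms: dibromomethane, BrCBr
Why: Takai–Oshima–Lombardo methylenation uses a non-basic gem-dizinc/titanium reagent that attacks ketones but not lactones, and it is the usual choice for enolisable ketones with an α-stereocentre.

Step 5
Reactants: 8 methylene lactone
Product: 10 methyl (4R,8E)-4-hydroxy-9,13-dimethyl-5-methylidenetetradeca-8,12-dienoate, via potassium carboxylate 9 (not isolated)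
Conditions: KOH (1.05 equiv), MeOH/H2O, rt; evaporate to dryness; MeI, DMF, 0 °C to rt; crude product used at once
Reagents that add atoms: potassium hydroxide, [K+].[OH-]; iodomethane, CI
Why: Acyl–oxygen saponification leaves the C14–O bond intact, and SN2 O-methylation of the dry carboxylate is run without acid, so relactonisation should be slow.

Step 6
Reactants: 10 hydroxy ester
Product: 11 methyl (4R,8E)-4-(tert-butyldimethylsilyloxy)-9,13-dimethyl-5-methylidenetetradeca-8,12-dienoate
Conditions: TBSOTf, 2,6-lutidine, CH2Cl2, −78 to 0 °C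
Reagents that add atoms: tert-butyldimethylsilyl triflate, CC(C)(C)[Si](C)(C)OS(=O)(=O)C(F)(F)F
Why: Silyl triflate silylation of the secondary allylic alcohol is fast at low temperature and should outrun lactonisation.

Step 7
Reactants: 11 TBS ether methyl ester
Product: 12 methyl (4R,8E,12E)-4-(tert-butyldimethylsilyloxy)-14-hydroxy-9,13-dimethyl-5-methylidenetetradeca-8,12-dienoate
Conditions: SeO2 (cat.), tBuOOH, salicylic acid (cat.), CH2Cl2, 0 °C, stopped at partial conversion, 11 recycled
Reagents that add atoms: selenium dioxide, O=[Se]=O (delivers the oxygen); tert-butyl hydroperoxide, CC(C)(C)OO (re-oxidises selenium, ultimate oxygen source)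
Why: Catalytic SeO2 allylic oxidation (ene reaction, then [2,3]-sigmatropic shift) takes the E-methyl group of the most accessible terminal trisubstituted alkene, while the C1 methylene is less substituted and is deactivated by the adjacent silyloxy group.

Step 8
Reactants: 12 (E)-allylic alcohol
Product: 13 methyl (4R,8E,12E)-4-(tert-butyldimethylsilyloxy)-9,13-dimethyl-5-methylidene-14-(4,4,5,5-tetramethyl-1,3,2-dioxaborolan-2-yl)tetradeca-8,12-dienoate
Conditions: [Pd(MeCN)4](BF4)2 (5 mol%), B2pin2, DMSO/MeOH, rt to 40 °C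
Reagents that add atoms: bis(pinacolato)diboron, CC1(C)OB(OC1(C)C)B1OC(C)(C)C(C)(C)O1
Why: In the palladium-catalysed direct borylation of allylic alcohols, boron is delivered to the unsubstituted terminus of the syn π-allylpalladium, so the linear (E)-boronate is expected, and no other allylic leaving group is present now that the lactone is open.

Step 9
Reactants: 14 but-2-yne-1,4-diol
Product: 15 4-(triethylsilyloxy)but-2-yn-1-ol
Conditions: TESCl (1 equiv), imidazole, 14 (3 equiv), DMF, 0 °C
Reagents that add atoms: chlorotriethylsilane, CC[Si](Cl)(CC)CC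
Why: Statistical monosilylation with excess diol; unreacted diol is washed out with water.

Step 10
Reactants: 15 mono-TES butynediol
Product: 17 (Z)-3-iodo-4-(triethylsilyloxy)but-2-en-1-ol, via cyclic alkenylaluminate 16 (not isolated)
Conditions: NaAlH2(OCH2CH2OCH3)2, THF, 0 °C; EtOAc; I2, THF, −78 °C; aq. potassium sodium tartrate, Na2S2O3
Reagents that add atoms: NaAlH2(OCH2CH2OCH3)2, [Na+].COCCO[AlH2-]OCCOC (aluminium and alkoxides stay only in 16); iodine, II
Why: Hydroxyl-directed trans-hydroalumination of the propargylic alcohol puts aluminium on the distal alkyne carbon (C11) in a five-membered chelate, and iodinolysis with retention fixes iodine cis to the carbinol carbon C9.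

Step 11
Reactants: 17 (Z)-iodo allylic alcohol
Product: 18 (Z)-3-iodo-4-(triethylsilyloxy)but-2-enal
Conditions: MnO2, CH2Cl2, rt, dark; filtered and used at once
Reagents that add atoms: none
Why: MnO2 oxidation of an allylic alcohol is neutral and heterogeneous, which should avoid Z-to-E isomerisation of the β-iodo enal and loss of the TES group.

Step 12
Reactants: 13 (E)-allylboronate; 18 (Z)-β-iodo enal
Product: 20 methyl (4R,8E,12R,13R,14Z)-4-(tert-butyldimethylsilyloxy)-13-hydroxy-15-iodo-9-methyl-5-methylidene-12-(prop-1-en-2-yl)-16-(triethylsilyloxy)hexadeca-8,14-dienoate, via pinacol borate 19 (not isolated)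
Conditions: (R)-TRIP [(R)-3,3'-bis(2,4,6-triisopropylphenyl)-1,1'-binaphthyl-2,2'-diyl hydrogen phosphate] (10 mol%), 4 Å molecular sieves, toluene, −30 °C; aq. NaHCO3
Reagents that add atoms: none
Why: Chiral phosphoric acid-catalysed allylboration runs through a closed Zimmerman–Traxler chair in which the (E)-boronate places the C7 chain equatorial (anti C8/C9) and the catalyst, hydrogen-bonded to the boronate oxygen and the formyl hydrogen, exposes the Re face of 18; this sets 8R and the required C9 centre, whose descriptor is R while iodine sits on C11.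

Step 13
Reactants: 20 seco alcohol
Product: 21 methyl (4R,8E,12R,13R,14Z)-4-(tert-butyldimethylsilyloxy)-15-iodo-9-methyl-5-methylidene-12-(prop-1-en-2-yl)-13,16-bis(triethylsilyloxy)hexadeca-8,14-dienoate
Conditions: TESOTf, 2,6-lutidine, CH2Cl2, −78 °C
Reagents that add atoms: triethylsilyl triflate, CC[Si](CC)(CC)OS(=O)(=O)C(F)(F)F
Why: Silyl triflate silylation copes with the hindered secondary allylic alcohol without touching the ester, the iodide or the other silyl ethers.

Step 14
Reactants: 21 bis-TES methyl ester
Product: 23 (4R,8E,12R,13R,14Z)-4-(tert-butyldimethylsilyloxy)-15-iodo-9-methyl-5-methylidene-12-(prop-1-en-2-yl)-13,16-bis(triethylsilyloxy)hexadeca-8,14-dienoic acid, via trimethylstannyl ester 22 (not isolated)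
Conditions: Me3SnOH, 1,2-dichloroethane, 70 °C; wash with 0.01 M aq. KHSO4
Reagents that add atoms: trimethyltin hydroxide, C[Sn](C)(C)O
Why: Trimethyltin hydroxide cleaves unhindered methyl esters under almost neutral conditions that TES and TBS ethers and the alkenyl iodide should tolerate.

Step 15
Reactants: 23 seco acid; 24 N-hydroxyphthalimide
Product: 25 1,3-dioxoisoindolin-2-yl (4R,8E,12R,13R,14Z)-4-(tert-butyldimethylsilyloxy)-15-iodo-9-methyl-5-methylidene-12-(prop-1-en-2-yl)-13,16-bis(triethylsilyloxy)hexadeca-8,14-dienoate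
Conditions: DIC, DMAP (cat.), CH2Cl2, rt; short silica plug
Reagents that add atoms: none
Why: Steglich-type carbodiimide esterification is the standard route to redox-active esters, and all hydroxyl groups are blocked.

Step 16
Reactants: 25 seco (Z)-C11 iodide with the redox-active ester on C12
Product: 26 (4E,8R,9S,10E,14R)-14-(tert-butyldimethylsilyloxy)-5-methyl-1-methylidene-8-(prop-1-en-2-yl)-9-(triethylsilyloxy)-11-(triethylsilyloxymethyl)cyclotetradeca-4,10-diene
Conditions: NiCl2(glyme) (30 mol%), 2,2'-bipyridine (30 mol%), AgNO3 (0.3 equiv, electrode modifier), nBu4NBF4 (0.1 M), DMF, undivided cell, Mg anode, reticulated vitreous carbon cathode, constant current (about 2.5 F/mol), rt; 25 added by syringe pump over 12 h to a final 2 mM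
Reagents that add atoms: none
Why: Proposed new method: cathodically generated low-valent nickel–bipyridine inserts into the C11–I bond with retention of geometry, the resulting alkenylnickel passes one electron to the phthalimide ester, and N–O cleavage with loss of CO2 leaves the primary C12 radical, which recombines with divalent alkenylnickel to a trivalent nickel species that reductively eliminates the C11–C12 bond. The closest known reaction type is the intermolecular nickel-electrocatalytic decarboxylative coupling of redox-active esters with alkenyl iodides used for trisubstituted terpenoid alkenes; what is new is running it within one molecule to close a large ring. The single 14-membered carbocycle closes by end-to-end radical capture at nickel (a 15-membered nickelacycle) followed by C(sp2)–C(sp3) reductive elimination. No stereocentre is formed: C8, C9 and C14 are spectators and the cis C9/C12 relation is inherited from the (Z)-iodide, so the descriptors change to 10E and 9S only because iodine is replaced by carbon. The step needs ring closure to beat oligomerisation and hydrogen abstraction; addition at a rate matched to the current keeps free 25 at trace level, electron transfer from the substrate's own alkenylnickel would generate the radical with the chain already folded, and the radical is primary, unhindered and has only 4-exo or 5-endo paths to the C1 methylene. The silyl ethers on C9 and C18 are poor leaving groups, so β-elimination from the alkenylnickel to an allene is not expected.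

Step 17
Reactants: 26 trisilylated macrocycle
Product: 27 (4E,8R,9S,10E,14R)-14-(tert-butyldimethylsilyloxy)-11-(hydroxymethyl)-5-methyl-1-methylidene-8-(prop-1-en-2-yl)cyclotetradeca-4,10-dien-9-ol
Conditions: PPTS (cat.), MeOH/CH2Cl2, 0 °C to rt
Reagents that add atoms: none
Why: In this selective acid-catalysed methanolysis, TES ethers solvolyse far faster than a secondary TBS ether, and the medium is too weakly acidic to ionise the allylic alcohols.

Step 18
Reactants: 27 C9,C18-diol
Product: 28 (4E,8R,9S,10E,14R)-9-acetoxy-11-(acetoxymethyl)-14-(tert-butyldimethylsilyloxy)-5-methyl-1-methylidene-8-(prop-1-en-2-yl)cyclotetradeca-4,10-diene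
Conditions: Ac2O, pyridine, DMAP (cat.), CH2Cl2, rt
Reagents that add atoms: acetic anhydride, CC(=O)OC(C)=O
Why: DMAP-catalysed acylation takes both free hydroxyl groups while C14 remains blocked.

Step 19
Reactants: 28 diacetate TBS ether
Product: 29 target CNP0077636.1, (4E,8R,9S,10E,14R)-9-acetoxy-11-(acetoxymethyl)-5-methyl-1-methylidene-8-(prop-1-en-2-yl)cyclotetradeca-4,10-dien-14-ol
Conditions: HF·pyridine, pyridine, THF, 0 °C to rt
Reagents that add atoms: none
Why: Buffered fluoride desilylation is non-basic, so the two allylic acetates should neither migrate nor hydrolyse.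

**Compound list**
1 | (R)-5-oxotetrahydrofuran-2-carboxylic acid | O=C1CC[C@@H](O1)C(=O)O | starting material
2 | allyl hydrogen malonate | C=CCOC(=O)CC(=O)O | starting material
3 | (R)-5-(imidazole-1-carbonyl)dihydrofuran-2(3H)-one | O=C1CC[C@@H](O1)C(=O)n1ccnc1 | intermediate (not isolated)
4 | allyl 3-oxo-3-[(2R)-5-oxotetrahydrofuran-2-yl]propanoate | O=C1CC[C@@H](O1)C(=O)CC(=O)OCC=C | intermediate
5 | geranyl bromide | CC(C)=CCC/C(C)=C/CBr | starting material
6 | allyl (4E)-5,9-dimethyl-2-[(2R)-5-oxotetrahydrofuran-2-carbonyl]deca-4,8-dienoate (C2 epimers) | O=C1CC[C@@H](O1)C(=O)C(C/C=C(\C)CCC=C(C)C)C(=O)OCC=C | intermediate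
7 | (5R)-5-[(4E)-5,9-dimethyldeca-4,8-dienoyl]dihydrofuran-2(3H)-one | O=C1CC[C@@H](O1)C(=O)CC/C=C(\C)CCC=C(C)C | intermediate
8 | (5R)-5-[(5E)-6,10-dimethylundeca-1,5,9-trien-2-yl]dihydrofuran-2(3H)-one | O=C1CC[C@@H](O1)C(=C)CC/C=C(\C)CCC=C(C)C | intermediate
9 | potassium (4R,8E)-4-hydroxy-9,13-dimethyl-5-methylidenetetradeca-8,12-dienoate | [K+].[O-]C(=O)CC[C@@H](O)C(=C)CC/C=C(\C)CCC=C(C)C | intermediate (not isolated)
10 | methyl (4R,8E)-4-hydroxy-9,13-dimethyl-5-methylidenetetradeca-8,12-dienoate | COC(=O)CC[C@@H](O)C(=C)CC/C=C(\C)CCC=C(C)C | intermediate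
11 | methyl (4R,8E)-4-(TBS-oxy)-9,13-dimethyl-5-methylidenetetradeca-8,12-dienoate | COC(=O)CC[C@@H](O[Si](C)(C)C(C)(C)C)C(=C)CC/C=C(\C)CCC=C(C)C | intermediate
12 | methyl (4R,8E,12E)-4-(TBS-oxy)-14-hydroxy-9,13-dimethyl-5-methylidenetetradeca-8,12-dienoate | COC(=O)CC[C@@H](O[Si](C)(C)C(C)(C)C)C(=C)CC/C=C(\C)CC/C=C(\C)CO | intermediate
13 | (12E)-allyl pinacol boronate of 12 | COC(=O)CC[C@@H](O[Si](C)(C)C(C)(C)C)C(=C)CC/C=C(\C)CC/C=C(\C)CB1OC(C)(C)C(C)(C)O1 | intermediate
14 | but-2-yne-1,4-diol | OCC#CCO | starting material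
15 | 4-(triethylsilyloxy)but-2-yn-1-ol | OCC#CCO[Si](CC)(CC)CC | intermediate
16 | sodium cyclic alkenylaluminate (2,5-dihydro-1,2-oxaluminole ate complex, Al on C11) | [Na+].COCCO[Al-]1(OCCOC)OCC=C1CO[Si](CC)(CC)CC | intermediate (not isolated)
17 | (Z)-3-iodo-4-(triethylsilyloxy)but-2-en-1-ol | OC/C=C(/CO[Si](CC)(CC)CC)I | intermediate
18 | (Z)-3-iodo-4-(triethylsilyloxy)but-2-enal | O=C/C=C(/CO[Si](CC)(CC)CC)I | intermediate
19 | C9 O-pinacolboryl derivative of 20 | COC(=O)CC[C@@H](O[Si](C)(C)C(C)(C)C)C(=C)CC/C=C(\C)CC[C@H](C(=C)C)[C@@H](OB1OC(C)(C)C(C)(C)O1)/C=C(/CO[Si](CC)(CC)CC)I | intermediate (not isolated)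
20 | seco alcohol (methyl ester, C14 OTBS, C9 OH, C18 OTES, C11 iodide) | COC(=O)CC[C@@H](O[Si](C)(C)C(C)(C)C)C(=C)CC/C=C(\C)CC[C@H](C(=C)C)[C@@H](O)/C=C(/CO[Si](CC)(CC)CC)I | intermediate
21 | seco bis-TES methyl ester | COC(=O)CC[C@@H](O[Si](C)(C)C(C)(C)C)C(=C)CC/C=C(\C)CC[C@H](C(=C)C)[C@@H](O[Si](CC)(CC)CC)/C=C(/CO[Si](CC)(CC)CC)I | intermediate
22 | trimethylstannyl ester of 23 | C[Sn](C)(C)OC(=O)CC[C@@H](O[Si](C)(C)C(C)(C)C)C(=C)CC/C=C(\C)CC[C@H](C(=C)C)[C@@H](O[Si](CC)(CC)CC)/C=C(/CO[Si](CC)(CC)CC)I | intermediate (not isolated)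
23 | seco acid | OC(=O)CC[C@@H](O[Si](C)(C)C(C)(C)C)C(=C)CC/C=C(\C)CC[C@H](C(=C)C)[C@@H](O[Si](CC)(CC)CC)/C=C(/CO[Si](CC)(CC)CC)I | intermediate
24 | N-hydroxyphthalimide | O=C1c2ccccc2C(=O)N1O | starting material
25 | seco (Z)-C11 iodide N-hydroxyphthalimide ester (key-step precursor) | O=C1c2ccccc2C(=O)N1OC(=O)CC[C@@H](O[Si](C)(C)C(C)(C)C)C(=C)CC/C=C(\C)CC[C@H](C(=C)C)[C@@H](O[Si](CC)(CC)CC)/C=C(/CO[Si](CC)(CC)CC)I | intermediate
26 | 14-membered macrocycle, C9 and C18 OTES, C14 OTBS (key-step product) | C=C1CC/C=C(\C)CC[C@H](C(=C)C)[C@@H](O[Si](CC)(CC)CC)/C=C(/CO[Si](CC)(CC)CC)CC[C@H]1O[Si](C)(C)C(C)(C)C | intermediate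
27 | macrocyclic C9,C18-diol, C14 OTBS | C=C1CC/C=C(\C)CC[C@H](C(=C)C)[C@@H](O)/C=C(/CO)CC[C@H]1O[Si](C)(C)C(C)(C)C | intermediate
28 | macrocyclic C9,C18-diacetate, C14 OTBS | C=C1CC/C=C(\C)CC[C@H](C(=C)C)[C@@H](OC(C)=O)/C=C(/COC(C)=O)CC[C@H]1O[Si](C)(C)C(C)(C)C | intermediate
29 | CNP0077636.1 | C=C1CC/C=C(\C)CC[C@H](C(=C)C)[C@@H](OC(C)=O)/C=C(/COC(C)=O)CC[C@H]1O | target

**Step count**
Total step count: 19. Longest linear sequence: 16 steps (steps 1–8 and 12–19, from 1).

**Steps most likely to fail**

Step 16 (macrocyclisation).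
- Risks: the C12 radical may be captured by the alkenylnickel of a second molecule, which leads to oligomerisation. It may abstract hydrogen from the solvent, or undergo a 1,5-hydrogen shift from allylic C2, before it meets nickel. Iodine may also be lost reductively at C11.
- Fallback (sets out from 11 and 17, comes back at 27): the C11–C12 bond is made first in the known intermolecular mode, and the ring is then closed at C8–C9 by a Nozaki–Hiyama allylation, a macrocyclisation established for cembranoid rings.
- LiOH saponification of 11 gives the carboxylic acid F1, and DIC with 24 gives its N-hydroxyphthalimide ester F2.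
- Nickel-electrocatalytic decarboxylative alkenylation of F2 with excess 17, at normal concentration, gives the coupled allylic alcohol F3.
- MnO2 gives the enal F4, SeO2/tBuOOH gives the terminal hydroxy enal F5, and an Appel reaction (CBr4, PPh3) gives the bromo enal F6.
- Slow addition of F6 to CrCl2 in THF closes the ring to the anti homoallylic alcohol F7, and PPTS in MeOH removes the C18 TES group to give 27.
- The anti C8/C9 relation follows from the chair transition state. Its sense relative to C14 rests on the macrocyclic conformation, so a diastereomer separation must be allowed for.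

Step 12 (allylboration).
- Risks: insufficient facial control by the catalyst on a conjugated β-iodo enal, erosion of the anti relation if the boronate geometry is not uniform, and Z-to-E isomerisation of the aldehyde during a slow reaction.
- Fallback (sets out from 12 and 18, comes back at 20): boron is exchanged for silicon and Brønsted-acid catalysis for Lewis-base catalysis.
- MsCl/Et3N and then LiCl convert 12 into the allylic chloride F8 with the geometry kept.
- HSiCl3, CuCl (cat.) and iPr2NEt in Et2O give the (E)-allyltrichlorosilane F9 without passing through a π-allyl metal species.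
- Addition of F9 to 18 under a chiral 2,2'-bispyrrolidine-derived bisphosphoramide proceeds through a closed chair at hexacoordinate silicon, a method best suited to conjugated aldehydes, and gives the trichlorosilyl ether F10. Aqueous NaHCO3 work-up gives 20.

Step 7 (allylic oxidation).
- Risks: competing ene attack at the internal C4=C5 alkene, and over-oxidation of the allylic alcohol.
- Fallback (sets out from 11, comes back at 12): the isopropylidene end is degraded and the (E)-allylic alcohol is rebuilt by olefination.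
- NBS in aqueous THF gives the terminal bromohydrin F11, and K2CO3 in MeOH gives the terminal epoxide F12.
- H5IO6 cleaves F12 to the C8 aldehyde F13.
- Wittig reaction of F13 with 2-(triphenylphosphoranylidene)propanal gives the (E)-enal F14, and Luche reduction (NaBH4, CeCl3·7H2O, MeOH) gives 12.

**Further compounds**
F1 | step 16 | (4R,8E)-4-(TBS-oxy)-9,13-dimethyl-5-methylidenetetradeca-8,12-dienoic acid | OC(=O)CC[C@@H](O[Si](C)(C)C(C)(C)C)C(=C)CC/C=C(\C)CCC=C(C)C
F2 | step 16 | 1,3-dioxoisoindolin-2-yl ester of F1 | O=C1c2ccccc2C(=O)N1OC(=O)CC[C@@H](O[Si](C)(C)C(C)(C)C)C(=C)CC/C=C(\C)CCC=C(C)C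
F3 | step 16 | (2E,6R,10E)-6-(TBS-oxy)-11,15-dimethyl-7-methylidene-3-(triethylsilyloxymethyl)hexadeca-2,10,14-trien-1-ol | OC/C=C(/CO[Si](CC)(CC)CC)CC[C@@H](O[Si](C)(C)C(C)(C)C)C(=C)CC/C=C(\C)CCC=C(C)C
F4 | step 16 | (2E,6R,10E)-enal from F3 | O=C/C=C(/CO[Si](CC)(CC)CC)CC[C@@H](O[Si](C)(C)C(C)(C)C)C(=C)CC/C=C(\C)CCC=C(C)C
F5 | step 16 | (2E,6R,10E,14E)-16-hydroxy enal | O=C/C=C(/CO[Si](CC)(CC)CC)CC[C@@H](O[Si](C)(C)C(C)(C)C)C(=C)CC/C=C(\C)CC/C=C(\C)CO
F6 | step 16 | (2E,6R,10E,14E)-16-bromo enal | O=C/C=C(/CO[Si](CC)(CC)CC)CC[C@@H](O[Si](C)(C)C(C)(C)C)C(=C)CC/C=C(\C)CC/C=C(\C)CBr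
F7 | step 16 | macrocycle with free C9 OH, C18 OTES, C14 OTBS | C=C1CC/C=C(\C)CC[C@H](C(=C)C)[C@@H](O)/C=C(/CO[Si](CC)(CC)CC)CC[C@H]1O[Si](C)(C)C(C)(C)C
F8 | step 12 | (12E)-allylic chloride from 12 | COC(=O)CC[C@@H](O[Si](C)(C)C(C)(C)C)C(=C)CC/C=C(\C)CC/C=C(\C)CCl
F9 | step 12 | (12E)-allyltrichlorosilane | COC(=O)CC[C@@H](O[Si](C)(C)C(C)(C)C)C(=C)CC/C=C(\C)CC/C=C(\C)C[Si](Cl)(Cl)Cl
F10 | step 12 | C9 O-trichlorosilyl derivative of 20 | COC(=O)CC[C@@H](O[Si](C)(C)C(C)(C)C)C(=C)CC/C=C(\C)CC[C@H](C(=C)C)[C@@H](O[Si](Cl)(Cl)Cl)/C=C(/CO[Si](CC)(CC)CC)I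
F11 | step 7 | terminal bromohydrin of 11 (C8 epimers) | COC(=O)CC[C@@H](O[Si](C)(C)C(C)(C)C)C(=C)CC/C=C(\C)CCC(Br)C(C)(C)O
F12 | step 7 | terminal epoxide of 11 (C8 epimers) | COC(=O)CC[C@@H](O[Si](C)(C)C(C)(C)C)C(=C)CC/C=C(\C)CCC1OC1(C)C
F13 | step 7 | C8 aldehyde | COC(=O)CC[C@@H](O[Si](C)(C)C(C)(C)C)C(=C)CC/C=C(\C)CCC=O
F14 | step 7 | (12E)-enal corresponding to 12 | COC(=O)CC[C@@H](O[Si](C)(C)C(C)(C)C)C(=C)CC/C=C(\C)CC/C=C(\C)C=O
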